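The runs were generated by integration for substances that don't exist, noise included.

If you want a quick number for gamma and epsilon, here is mine, set beside your hunch.

in all of them: free catalyst 0.90 mM
- violet: substrate 0.046 M; partner 0.0945 M (fed, over 2.0 s); temperature −15 °C; run made earlier; the fed solution adds 0.10 times the starting volume
- green: substrate 0.055 M; partner 0.0945 M (fed, over 2.0 s); temperature 0 °C; run made earlier; the fed solution adds 0.10 times the starting volume
- gamma: substrate 0.060 M; partner 0.0945 M; temperature 0 °C; everything together at the start, the whole solution of partner included, so that from the start the volume is larger by 0.10 times the starting volume; time 2.5 min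
- epsilon: substrate 0.090 M; partner 0.0945 M (fed, over 2.0 s); temperature 0 °C; the fed solution adds 0.10 times the starting volume; time 2.5 min

violet run (percent of the substrate charged)

| time / min | target / % | isomer of the product / % | substrate / % |
|---|---|---|---|
| 0.333 | 7.4 | 0.8 | 91.9 |
| 0.500 | 11.1 | 1.4 | 87.2 |
| 0.833 | 17.0 | 2.9 | 80.1 |
| 2.00 | 28.8 | 11.8 | 58.7 |
| 3.00 | 35.2 | 19.4 | 44.6 |

green run (percent of the substrate charged)

| time / s | target / % | isomer of the product / % | substrate / % |
|---|---|---|---|
| 12.0 | 10.7 | 2.6 | 88.3 |
| 25.0 | 18.0 | 4.5 | 75.2 |
| 40.0 | 26.6 | 8.8 | 65.2 |
| 50.0 | 32.8 | 10.1 | 57.3 |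
| 60.0 | 36.2 | 12.6 | 50.9 |
| 80.0 | 45.2 | 14.7 | 41.0 |

(scatter of a reading: 0.5 percentage points)

- charges are per starting volume, the dose included; the dosed solution carries all of it

- which of the two ends with the higher share of target in all that became target or isomer of the product ("neither" if they lie within 2 percentage points) (gamma / epsilon / neither)
- share of target in all that became target or isomer of the product, gamma
- share of target in all that became target or isomer of the product, epsilon

I look for the moment when control changes hands, from how fast each product is made to the balance between the two. In the green run at 0 °C, the share of target in the two products reads 80.5% at 12.0 s. It then reads 75.1% at 40.0 s and 75.5% at 80.0 s, so within the scatter I see a plateau from 40.0 s on. The violet run at −15 °C shows none: its share is still falling, from 90.2% to 64.5% at its last reading. So I pool the four plateau readings of the green run: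

c(target) summed: 141%

c(isomer of the product) summed: 46.2%

s = c(target) / (c(target) + c(isomer of the product)) = 75.3%

I call s the plateau share; it is a reading and carries their scatter, and I take it as the sign of thermodynamic rather than kinetic control in the green run. Gamma and epsilon both stand at 0 °C and are read at 2.5 min, which is later than the start of the green plateau by a factor of 3.75. So I commit to s for both, and to neither. I assume that the plateau holds past the last green reading at 80.0 s and does not depend on the charges or on how the partner goes in, though epsilon's substrate charge of 0.090 M is larger than the green one of 0.055 M.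

Your forecast says neither, with 70% for gamma and 70% for epsilon: “Extrapolated to 150 s, isomer is about 30% of product”. We agree on the verdict and differ by 5.3 percentage points on the number.

The simulation gives neither, with 73.8% for gamma and 73.9% for epsilon, so the forecast holds: its 70% for gamma lies 3.8 points below the simulated gamma, and s lies 1.5 points above it.

    partner + catalyst intermediate A → catalyst intermediate B (k = 1800 L mol⁻¹ s⁻¹, Ea = 40.0 kJ mol⁻¹)
    target ⇌ isomer of the product (K = 0.360, k = 0.0610 s⁻¹, Ea = 77.0 kJ mol⁻¹, ΔH = −35.0 kJ mol⁻¹)
    catalyst intermediate C → free catalyst + target (k = 120 s⁻¹, Ea = 47.0 kJ mol⁻¹)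
    catalyst intermediate B ⇌ by-product + catalyst intermediate C (K = 0.0310 M, k = 6.60 s⁻¹, Ea = 53.0 kJ mol⁻¹, ΔH = −4.00 kJ mol⁻¹)
    substrate + free catalyst ⇌ catalyst intermediate A (K = 23.0 L mol⁻¹, k = 15.0 L mol⁻¹ s⁻¹, Ea = 35.0 kJ mol⁻¹, ΔH = −39.0 kJ mol⁻¹)
    (constants at 0 °C)

The same reckoning goes on gamma read early, at 40 s, where I read the green plateau as beginning, so s gives 75.3% there. That early gamma gives 76.0%, with target at 26.9% and isomer of the product at 8.51% of the substrate charged. In that early gamma, substrate still stands at 64.4% of its charge.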